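# Proposed synthesis of (1S,2S,5S,6R)-2,6-bis(3,4-dimethoxyphenyl)-3,7-dioxabicyclo[3.3.0]octan-1-ol (CNP0422369.10)

Atom labels used for every compound: C1 is the carbinol bridgehead, C2 its aryl-bearing neighbour, then O3, C4, C5 (the CH bridgehead), C6 (second aryl-bearing carbon), O7 and C8. Ring A is C5–C6–O7–C8–C1 and ring B is C1–C2–O3–C4–C5. Ar is 3,4-dimethoxyphenyl.

Compound numbers: 1 meso anhydride; 2 half-ester; 3 aryl bromide; 4 acid chloride; 5 aryl Grignard reagent; 6 keto ester; 7 potassium enolate; 8 hydroxy ketone; 9 diol; 10 acetonide (precursor of the key step); 11 ozonide; 12 diol ester; 13 lactone alcohol (product of the key step); 14 silyl ether; 15 aryllithium; 16 lactol; 17 ring A ether; 18 primary alcohol; 19 tosylate; 20 diol tosylate; 21 target.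

## Analysis of the target

Target 21 is a 3,7-dioxabicyclo[3.3.0]octane (two fused oxolanes) with a tertiary hydroxyl at the bridgehead C1 and 3,4-dimethoxyphenyl groups at C2 and C6. The four stereocentres C1, C2, C5 and C6 are contiguous and have the configuration (1S,2S,5S,6R). Read in three dimensions, these descriptors place the C1 hydroxyl and the C5 hydrogen on opposite faces, so the two rings are trans-fused; the bicycle is strained and must be closed under kinetic control. On ring A the C6 aryl group is trans to C4 (cis to H-5); on ring B the C2 aryl group is trans to the C1 hydroxyl and cis to C8. Both benzylic C–O bonds carry electron-rich arenes and ionize under acid, which would scramble C2 and C6; the arenes are also oxidizable. The difficulty lies in a fully substituted carbinol centre flanked by two benzylic ether centres, together with a ring fusion that no equilibration will deliver. The strategy rests on one feature: C4 and C8 are oxygenated methylene groups on the adjacent carbons C5 and C1. Joined to each other they are the olefinic carbons of a cyclobutene C1–C5–C4=C8, on which C2 and C6 are cis (the pattern of a meso cis-1,2-diacid) and the C1 oxygen is anti to C6.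

## Retrosynthetic reasoning

21 to 20. The O3–C4 bond of ring B is cut last. This keeps the strained trans-fused bicycle out of every earlier step, and the closure is an irreversible displacement in which the C2 oxygen is the nucleophile, so the benzylic centre C2 is not touched. The forward step must favour the five-membered closure by the secondary C2 alkoxide over any reaction of the tertiary C1 alkoxide. Diol tosylate 20 is traced back through functional-group changes to tosylate 19, alcohol 18 and silyl ether 17, with the C1/C2 diol held as an acetonide until the end.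

17 to 16, then to 14 and 15. The C6–aryl bond is cut, with the C6–H bond behind it. In lactone 14 ring A already exists and C6 is its carbonyl carbon, so one equivalent of aryllithium 15 gives hemiketal 16 and an ionic reduction fixes C6. Introducing the second arene this late keeps it away from the oxidative key step. The forward reduction must deliver hydride cis to C4.

14 to 13 to 10 (key disconnection). The lactone bond C6–O7 is cut and C4 is reconnected to C8 as an alkene. The two hydroxymethyl arms of 13 become the double bond of cyclobutene 10. The relation between C1 and C5, which in the open chain leads to the trans ring fusion, is in 10 a relation between substituents on a rigid four-membered ring. The forward step has to cleave the alkene in the presence of an electron-rich arene, deliver both carbons as carbinols and leave C5 untouched; lactonization of the C8 hydroxyl onto the C6 ester then closes ring A and leaves the C4 hydroxyl free, so the two arms are differentiated without a protecting group.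

10 to 9 to 8. The acetonide is opened to diol 9, and the C2–H bond is cut back to ketone 8. The free tertiary hydroxyl of 8 serves as the anchor for a chelate, so C2 is derived from C1.

8 to 6 (through enolate 7). The C1–O bond is cut. On the cyclobutene the only neighbouring substituent is the C6 ester on C5, so an electrophilic oxygen enters the enolate anti to it; this places the oxygen anti to C6 and keeps C2 cis to C6.

6 to 2 and 3. The C2–aryl bond is cut to an acyl electrophile (acid chloride 4) and the Grignard reagent 5 made from bromide 3. The C1 centre of 6 need not survive this step, since it is planarized in 7.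

2 to 1. Half-ester 2 comes from the meso anhydride 1 by differentiating its enantiotopic carbonyl groups. This single event decides the absolute configuration of C5 and which carbonyl carbon becomes C2 and which C6; every other stereocentre is derived from C5.

## Alternatives that were turned down

Alternative 1: Both C–O bonds at C1 and C2 are traced back to an exocyclic (E)-alkene on a γ-lactone in which C8 is the carbonyl carbon and C4 the O-methylene, the benzylidene lactone A2. The forward key step is an osmium-catalysed syn-dihydroxylation of A2 on the face away from the C5 side chain, giving lactone diol A1. For it: C1 and C2 arise in one catalytic operation, their relative configuration is fixed by the alkene geometry, and the conditions are mild toward the arenes. On this point the alternative is stronger than the chosen route, which needs two operations (steps 3 and 4) and a chelate to set the same pair. Against it: face selection rests on one substituent of a flexible five-membered ring. A2 itself needs an independent asymmetric construction of C5 and C6. The lactone of A1 joins C4 to C8 through an oxygen that the target does not contain, so after the key step it must be reduced and both rings still have to be closed, including the trans-fused one, with three other hydroxyl groups in the molecule. The chosen strategy instead relates C1 to C5 on a rigid four-membered ring, has ring A in place as soon as the key step is over, and obtains C4 and C8 already differentiated.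

Alternative 2: O3–C4 and O7–C8 are both cut, which leads to the open-chain bis-tosylate A4 (C1 as a triethylsilyl ether, free benzylic hydroxyls at C2 and C6). In the forward key step a hydride base turns both benzylic hydroxyls into alkoxides and each closes a ring by 5-exo-tet displacement, giving A3, the triethylsilyl ether of 21. For it: both rings form in one operation, both benzylic centres keep their configuration because oxygen is the nucleophile, crossed closures are excluded by ring size, and the protected C1 oxygen cannot compete. In this last respect it is stronger than step 13 of the chosen route, where the tertiary hydroxyl is free. Against it: A4 carries four contiguous stereocentres, one of them fully substituted, in an open chain, and the disconnection offers no element that sets C1 relative to C5. A hindered tertiary silyl ether must be made and removed, two primary sulfonates must be installed beside two secondary benzylic alcohols, and the second closure still has to form the trans-fused bicycle. The chosen strategy spends its steps on exactly the relation that this alternative leaves open, at the price of a longer linear end game.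

Alternative 3: C5–C6 and C6–O7 are cut; C6 and its arene come from the aryl aldehyde dimethyl acetal A7, the rest from the diol allylsilane A6. In the forward key step a silyl triflate exchanges the C8 hydroxyl into the acetal and ionizes it to the O7=C6 oxocarbenium ion, which the allylsilane captures through C5 with loss of silicon, giving the 2-aryl-3-vinyl oxolane A5. For it: two bonds, ring A and the centres C5 and C6 are made in one step from a simple aromatic building block; in convergence and step economy at this stage it is stronger than the chosen route. Against it: C5 must form with its vinyl group cis to the C1 hydroxyl and trans to the C6 arene, and this outcome depends on a transition-state geometry around a fully substituted C1 that is hard to predict. The vicinal C1/C8 diol of A6 can rest as a cyclic acetal with A7, the strongly Lewis acidic medium acts on a benzylic silyl ether at C2, and the vinyl group carries one carbon too many, so C4 must be unveiled later by cleavage and reduction. The chosen strategy fixes C5 before any ring is formed and reads C1 from it on the cyclobutene, giving up convergence for certainty at the ring fusion.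

Key step: step 6

Assumption: quinine is taken to deliver the (1S,2R) half-ester 2 from anhydride 1; should the sense of induction on this substrate be the opposite, the pseudo-enantiomeric quinidine is used in step 1 and nothing else changes.

## Route

Step 1
Reactants: 1 cis-cyclobut-3-ene-1,2-dicarboxylic anhydride
Product: 2 (1S,2R)-2-(methoxycarbonyl)cyclobut-3-ene-1-carboxylic acid
Conditions: MeOH (3 equiv), quinine (1.1 equiv), toluene, −55 °C; then aq. HCl
Reagents that add atoms: methanol, CO
Why: Alkaloid-mediated desymmetrizing methanolysis of a meso anhydride; the chiral amine differentiates the two enantiotopic carbonyl groups, which fixes C5 (the ester-bearing carbon) and decides that the acid carbon becomes C2 and the ester carbon C6.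

Step 2
Reactants: 2 (1S,2R)-2-(methoxycarbonyl)cyclobut-3-ene-1-carboxylic acid; 3 4-bromo-1,2-dimethoxybenzene
Product: 6 methyl (1R,2S)-2-(3,4-dimethoxybenzoyl)cyclobut-3-ene-1-carboxylate, via acid chloride 4 (not isolated), via arylmagnesium bromide 5 (not isolated)
Conditions: 2, (COCl)2, DMF (cat.), CH2Cl2, 0 °C → rt, evaporation; 3, Mg, THF, 40 °C; 5 added to 4, Fe(acac)3 (3 mol %), THF, −78 °C
Reagents that add atoms: none
Why: Acid chloride formation followed by iron-catalysed acylation of an aryl Grignard reagent, which is fast at −78 °C and leaves the methyl ester alone. The C1 centre may epimerize but is planarized in step 3, and C5, the less acidic position, is not affected.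

Step 3
Reactants: 6 methyl (1R,2S)-2-(3,4-dimethoxybenzoyl)cyclobut-3-ene-1-carboxylate
Product: 8 methyl (1R,2R)-2-(3,4-dimethoxybenzoyl)-2-hydroxycyclobut-3-ene-1-carboxylate, via potassium enolate 7 (not isolated)
Conditions: KN(SiMe3)2 (1.1 equiv), THF, −78 °C; trans-3-phenyl-2-(phenylsulfonyl)oxaziridine, −78 °C; AcOH, −78 °C
Reagents that add atoms: trans-3-phenyl-2-(phenylsulfonyl)oxaziridine, O=S(=O)(c1ccccc1)N1OC1c1ccccc1
Why: Enolate hydroxylation with an N-sulfonyloxaziridine (Davis oxidation); the ketone α-proton at C1 is removed selectively and the oxidant attacks the α-carbon of the dienolate. It approaches the flat C1 from the face anti to the C6 ester on the neighbouring C5, so the oxygen ends trans and the aroyl group cis to that ester. The cold acidic quench protonates the tertiary alkoxide before it can fragment.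

Step 4
Reactants: 8 methyl (1R,2R)-2-(3,4-dimethoxybenzoyl)-2-hydroxycyclobut-3-ene-1-carboxylate
Product: 9 methyl (1R,2R)-2-[(S)-(3,4-dimethoxyphenyl)(hydroxy)methyl]-2-hydroxycyclobut-3-ene-1-carboxylate
Conditions: Zn(BH4)2, Et2O, −20 → 0 °C; H2O
Reagents that add atoms: none
Why: Chelation-controlled reduction of an α-hydroxy ketone: zinc bridges the C1 hydroxyl and the C2 carbonyl oxygen, and the two faces of the carbonyl are then flanked by C8 (a ring sp2 CH) and by C5 (carrying the ester that is cis to C2). Hydride enters from the C8 side and gives the (S)-carbinol; ester and alkene are inert to this reagent at low temperature. The crude diol is taken on at once.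

Step 5
Reactants: 9 methyl (1R,2R)-2-[(S)-(3,4-dimethoxyphenyl)(hydroxy)methyl]-2-hydroxycyclobut-3-ene-1-carboxylate
Product: 10 methyl (3R,4R,8S)-8-(3,4-dimethoxyphenyl)-6,6-dimethyl-5,7-dioxaspiro[3.4]oct-1-ene-3-carboxylate
Conditions: 2-methoxypropene, PPTS (cat.), CH2Cl2, 0 °C; Et3N
Reagents that add atoms: 2-methoxypropene, COC(C)=C
Why: Acid-catalysed ketalization of a 1,2-diol with an enol ether, fast at 0 °C under a weak acid that does not ionize the benzylic alcohol. Tying O1 to O2 also stops the C2 hydroxyl from lactonizing onto the cis C6 ester, which is thereby reserved for the C8 hydroxyl in step 6.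

Step 6
Reactants: 10 methyl (3R,4R,8S)-8-(3,4-dimethoxyphenyl)-6,6-dimethyl-5,7-dioxaspiro[3.4]oct-1-ene-3-carboxylate
Product: 13 (4S,5S,9R)-4-(3,4-dimethoxyphenyl)-9-(hydroxymethyl)-2,2-dimethyl-1,3,7-trioxaspiro[4.4]nonan-8-one, via ozonide 11 (not isolated), via diol ester 12 (not isolated)
Conditions: O3/O2, CH2Cl2, −78 °C (Sudan Red 7B as end-point indicator); N2 purge; MeOH, NaBH4, −78 → 0 °C; pH 7 buffer
Reagents that add atoms: ozone, [O-][O+]=O
Why: Ozone adds as a 1,3-dipole to the strained C4=C8 bond; the primary ozonide cycloreverts to a carbonyl and a carbonyl oxide that are held together by the C1–C5 bond and recombine to the bicyclic ozonide 11. Borohydride opens the peroxide bridge and reduces both unveiled aldehydes, giving the C4 and C8 carbinols of 12. The C8 alkoxide then acylates on the C6 ester in a 5-exo-trig closure that forms C6–O7 and ring A (C5, C6, O7, C8, C1), helped by the fully substituted C1; the C4 hydroxyl could reach C6 only through a four-membered ring and stays free. The closest known reaction type is the ozonolysis of cyclobutenes with borohydride work-up to 1,4-diols, followed by the usual lactonization of a γ-hydroxy ester. No stereocentre is created: C1, C2 and C5 are carried over, and the cis/anti array built on the four-membered ring becomes the open-chain array that later gives the trans ring fusion. The step needs chemoselectivity for the alkene over the dimethoxyarene, which ring strain, −78 °C and the indicator dye should secure. It also needs C5 to survive the moment when it is α to both the ester and the C4 aldehyde with the acetonide oxygen in the β position; this is secured because C4 stays masked as an acetal carbon of the ozonide until hydride is present, so the aldehyde is reduced as it forms. Borohydride is kept near stoichiometric and the mixture at or below 0 °C so that the lactone is not reduced further.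

Step 7
Reactants: 13 (4S,5S,9R)-4-(3,4-dimethoxyphenyl)-9-(hydroxymethyl)-2,2-dimethyl-1,3,7-trioxaspiro[4.4]nonan-8-one
Product: 14 (4S,5S,9R)-9-({[tert-butyl(diphenyl)silyl]oxy}methyl)-4-(3,4-dimethoxyphenyl)-2,2-dimethyl-1,3,7-trioxaspiro[4.4]nonan-8-one
Conditions: t-BuPh2SiCl, imidazole, DMF, 0 °C → rt
Reagents that add atoms: tert-butyl(chloro)diphenylsilane, CC(C)(C)[Si](Cl)(c1ccccc1)c1ccccc1
Why: Silylation of the primary C4 hydroxyl; this silyl ether is chosen because it withstands the aryllithium of step 8 and the Lewis acid of step 9, and it keeps the C4 oxygen from acting as a nucleophile.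

Step 8
Reactants: 14 (4S,5S,9R)-9-({[tert-butyl(diphenyl)silyl]oxy}methyl)-4-(3,4-dimethoxyphenyl)-2,2-dimethyl-1,3,7-trioxaspiro[4.4]nonan-8-one; 3 4-bromo-1,2-dimethoxybenzene
Product: 16 (4S,5S,9R)-9-({[tert-butyl(diphenyl)silyl]oxy}methyl)-4,8-bis(3,4-dimethoxyphenyl)-2,2-dimethyl-1,3,7-trioxaspiro[4.4]nonan-8-ol, via aryllithium 15 (not isolated)
Conditions: 3, n-BuLi, THF, −78 °C; then 14, −78 °C; AcOH, −78 °C
Reagents that add atoms: none
Why: Bromine–lithium exchange and addition of the aryllithium to a γ-lactone, which stops at the lithium hemiketalate at −78 °C as in aryl C-glycoside synthesis, so one arene is delivered to C6. Addition is faster than enolization at C5. The lactol is used crude as its mixture of C6 anomers.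

Step 9
Reactants: 16 (4S,5S,9R)-9-({[tert-butyl(diphenyl)silyl]oxy}methyl)-4,8-bis(3,4-dimethoxyphenyl)-2,2-dimethyl-1,3,7-trioxaspiro[4.4]nonan-8-ol
Product: 17 tert-butyl{[(4S,5S,8R,9S)-4,8-bis(3,4-dimethoxyphenyl)-2,2-dimethyl-1,3,7-trioxaspiro[4.4]nonan-9-yl]methoxy}diphenylsilane
Conditions: Et3SiH, BF3·OEt2, CH2Cl2, −78 → −40 °C; aq. NaHCO3
Reagents that add atoms: none
Why: Ionic reduction of a lactol: BF3·OEt2 ionizes the hemiketal to the aryl-stabilized O7=C6 oxocarbenium ion and the silane delivers hydride. In the favoured envelope (C1 as the flap, C1–O1 pseudoaxial, C1–C2 and C5–C4 pseudoequatorial) hydride adds on the inside face, cis to O1 and to C4, as it does in 2,3-O-isopropylidene furanosyl cations; the arene therefore ends trans to C4 (6R in target numbering), which is also the more stable C6 epimer. The acetonide and the silyl ether survive at this temperature.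

Step 10
Reactants: 17 tert-butyl{[(4S,5S,8R,9S)-4,8-bis(3,4-dimethoxyphenyl)-2,2-dimethyl-1,3,7-trioxaspiro[4.4]nonan-9-yl]methoxy}diphenylsilane
Product: 18 [(4S,5S,8R,9S)-4,8-bis(3,4-dimethoxyphenyl)-2,2-dimethyl-1,3,7-trioxaspiro[4.4]nonan-9-yl]methanol
Conditions: Bu4NF, THF, 0 °C → rt
Reagents that add atoms: none
Why: Fluoride-induced cleavage of the silyl ether; no other group in 17 responds to fluoride or to the mild basicity of the reagent.

Step 11
Reactants: 18 [(4S,5S,8R,9S)-4,8-bis(3,4-dimethoxyphenyl)-2,2-dimethyl-1,3,7-trioxaspiro[4.4]nonan-9-yl]methanol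
Product: 19 [(4S,5S,8R,9S)-4,8-bis(3,4-dimethoxyphenyl)-2,2-dimethyl-1,3,7-trioxaspiro[4.4]nonan-9-yl]methyl 4-methylbenzenesulfonate
Conditions: TsCl, Et3N, DMAP (cat.), CH2Cl2, 0 °C → rt
Reagents that add atoms: 4-methylbenzenesulfonyl chloride, Cc1ccc(cc1)S(Cl)(=O)=O
Why: Sulfonylation of the only free hydroxyl turns C4 into the electrophile for ring B while O1 and O2 are still tied up in the acetonide.

Step 12
Reactants: 19 [(4S,5S,8R,9S)-4,8-bis(3,4-dimethoxyphenyl)-2,2-dimethyl-1,3,7-trioxaspiro[4.4]nonan-9-yl]methyl 4-methylbenzenesulfonate
Product: 20 [(2R,3S,4S)-2-(3,4-dimethoxyphenyl)-4-[(S)-(3,4-dimethoxyphenyl)(hydroxy)methyl]-4-hydroxyoxolan-3-yl]methyl 4-methylbenzenesulfonate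
Conditions: AcOH/H2O (4:1), 45 °C
Reagents that add atoms: none
Why: Acid-catalysed hydrolysis of the isopropylidene ketal, which proceeds through the 2-propylidene oxocarbenium ion, so the C1–O and C2–O bonds are never broken and neither centre is touched. Aqueous acetic acid is weak enough to leave the benzylic ethers and the primary tosylate intact.

Step 13
Reactants: 20 [(2R,3S,4S)-2-(3,4-dimethoxyphenyl)-4-[(S)-(3,4-dimethoxyphenyl)(hydroxy)methyl]-4-hydroxyoxolan-3-yl]methyl 4-methylbenzenesulfonate
Product: 21 (1S,2S,5S,6R)-2,6-bis(3,4-dimethoxyphenyl)-3,7-dioxabicyclo[3.3.0]octan-1-ol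
Conditions: NaH (1.1 equiv), THF (0.01 M), 0 °C → rt; pH 7 buffer
Reagents that add atoms: none
Why: Intramolecular Williamson etherification, 5-exo-tet: the secondary benzylic C2 alkoxide displaces the primary C4 tosylate, forming O3–C4 and closing ring B with C2 untouched. The closure is irreversible, which is what lets the strained trans ring fusion form; the tertiary C1 alkoxide could close only a four-membered ring. Neutral work-up protects the acid-sensitive product.

## Compound list

1 | cis-cyclobut-3-ene-1,2-dicarboxylic anhydride (meso) | O=C1OC(=O)[C@H]2C=C[C@@H]12 | starting material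
2 | (1S,2R)-2-(methoxycarbonyl)cyclobut-3-ene-1-carboxylic acid | COC(=O)[C@@H]1C=C[C@@H]1C(=O)O | intermediate
3 | 4-bromo-1,2-dimethoxybenzene | COc1ccc(Br)cc1OC | starting material
4 | methyl (1R,2S)-2-(chlorocarbonyl)cyclobut-3-ene-1-carboxylate | COC(=O)[C@@H]1C=C[C@@H]1C(Cl)=O | intermediate (not isolated)
5 | (3,4-dimethoxyphenyl)magnesium bromide | COc1ccc([Mg]Br)cc1OC | intermediate (not isolated)
6 | methyl (1R,2S)-2-(3,4-dimethoxybenzoyl)cyclobut-3-ene-1-carboxylate | COC(=O)[C@@H]1C=C[C@@H]1C(=O)c2ccc(OC)c(OC)c2 | intermediate
7 | potassium enolate of 6 (C1=C2 enolate, enolate geometry not defined, C5 as in 6) | COC(=O)[C@@H]1C=CC1=C([O-])c2ccc(OC)c(OC)c2.[K+] | intermediate (not isolated)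
8 | methyl (1R,2R)-2-(3,4-dimethoxybenzoyl)-2-hydroxycyclobut-3-ene-1-carboxylate | COC(=O)[C@@H]1C=C[C@]1(O)C(=O)c2ccc(OC)c(OC)c2 | intermediate
9 | methyl (1R,2R)-2-[(S)-(3,4-dimethoxyphenyl)(hydroxy)methyl]-2-hydroxycyclobut-3-ene-1-carboxylate | COC(=O)[C@@H]1C=C[C@]1(O)[C@@H](O)c2ccc(OC)c(OC)c2 | intermediate
10 | methyl (3R,4R,8S)-8-(3,4-dimethoxyphenyl)-6,6-dimethyl-5,7-dioxaspiro[3.4]oct-1-ene-3-carboxylate | COC(=O)[C@@H]1C=C[C@@]12OC(C)(C)O[C@H]2c3ccc(OC)c(OC)c3 | intermediate
11 | secondary ozonide of 10 (2,3,7-trioxabicyclo[2.2.1]heptane with C4 and C8 as bridgehead acetal carbons; C1, C2, C5 as in 10, orientation of the peroxide bridge not defined) | COC(=O)[C@@H]1C2OOC(O2)[C@@]13OC(C)(C)O[C@H]3c4ccc(OC)c(OC)c4 | intermediate (not isolated)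
12 | methyl (2R)-2-[(4S,5S)-5-(3,4-dimethoxyphenyl)-4-(hydroxymethyl)-2,2-dimethyl-1,3-dioxolan-4-yl]-3-hydroxypropanoate | COC(=O)[C@H](CO)[C@@]1(CO)OC(C)(C)O[C@H]1c2ccc(OC)c(OC)c2 | intermediate (not isolated)
13 | (4S,5S,9R)-4-(3,4-dimethoxyphenyl)-9-(hydroxymethyl)-2,2-dimethyl-1,3,7-trioxaspiro[4.4]nonan-8-one | O=C1OC[C@@]2(OC(C)(C)O[C@H]2c3ccc(OC)c(OC)c3)[C@H]1CO | intermediate
14 | (4S,5S,9R)-9-({[tert-butyl(diphenyl)silyl]oxy}methyl)-4-(3,4-dimethoxyphenyl)-2,2-dimethyl-1,3,7-trioxaspiro[4.4]nonan-8-one | O=C1OC[C@@]2(OC(C)(C)O[C@H]2c3ccc(OC)c(OC)c3)[C@H]1CO[Si](c4ccccc4)(c5ccccc5)C(C)(C)C | intermediate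
15 | (3,4-dimethoxyphenyl)lithium | [Li]c1ccc(OC)c(OC)c1 | intermediate (not isolated)
16 | (4S,5S,9R)-9-({[tert-butyl(diphenyl)silyl]oxy}methyl)-4,8-bis(3,4-dimethoxyphenyl)-2,2-dimethyl-1,3,7-trioxaspiro[4.4]nonan-8-ol (both anomers at the hemiketal carbon C6 of the target numbering) | OC1(c2ccc(OC)c(OC)c2)OC[C@@]3(OC(C)(C)O[C@H]3c4ccc(OC)c(OC)c4)[C@H]1CO[Si](c5ccccc5)(c6ccccc6)C(C)(C)C | intermediate
17 | tert-butyl{[(4S,5S,8R,9S)-4,8-bis(3,4-dimethoxyphenyl)-2,2-dimethyl-1,3,7-trioxaspiro[4.4]nonan-9-yl]methoxy}diphenylsilane | COc1ccc([C@@H]2OC[C@@]3(OC(C)(C)O[C@H]3c4ccc(OC)c(OC)c4)[C@H]2CO[Si](c5ccccc5)(c6ccccc6)C(C)(C)C)cc1OC | intermediate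
18 | [(4S,5S,8R,9S)-4,8-bis(3,4-dimethoxyphenyl)-2,2-dimethyl-1,3,7-trioxaspiro[4.4]nonan-9-yl]methanol | COc1ccc([C@@H]2OC[C@@]3(OC(C)(C)O[C@H]3c4ccc(OC)c(OC)c4)[C@H]2CO)cc1OC | intermediate
19 | [(4S,5S,8R,9S)-4,8-bis(3,4-dimethoxyphenyl)-2,2-dimethyl-1,3,7-trioxaspiro[4.4]nonan-9-yl]methyl 4-methylbenzenesulfonate | COc1ccc([C@@H]2OC[C@@]3(OC(C)(C)O[C@H]3c4ccc(OC)c(OC)c4)[C@H]2COS(=O)(=O)c5ccc(C)cc5)cc1OC | intermediate
20 | [(2R,3S,4S)-2-(3,4-dimethoxyphenyl)-4-[(S)-(3,4-dimethoxyphenyl)(hydroxy)methyl]-4-hydroxyoxolan-3-yl]methyl 4-methylbenzenesulfonate | COc1ccc([C@@H]2OC[C@](O)([C@@H](O)c3ccc(OC)c(OC)c3)[C@H]2COS(=O)(=O)c4ccc(C)cc4)cc1OC | intermediate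
21 | (1S,2S,5S,6R)-2,6-bis(3,4-dimethoxyphenyl)-3,7-dioxabicyclo[3.3.0]octan-1-ol | COc1ccc([C@@H]2OC[C@]3(O)[C@H](c4ccc(OC)c(OC)c4)OC[C@@H]23)cc1OC | target

## Step count and least certain steps

Total: 13 steps. Longest linear sequence: 13 steps, from anhydride 1 to target 21; bromide 3 enters in steps 2 and 8.

Step 6 (key step). What may go wrong:
- Ozone may attack the dimethoxyarene once the alkene is consumed.
- C5 may enolize, or the acetonide oxygen may be lost by β-elimination, during the short time in which C4 is an aldehyde next to the ester.
- Borohydride may reduce the β-hydroxy ester or the lactone further.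

Fallback, by known chemistry that separates oxidation from cleavage: 10 is dihydroxylated with OsO4 (cat.) and N-methylmorpholine N-oxide in acetone/water on the ring face anti to the ester to give the cis-cyclobutanediol F1. NaIO4 in THF/pH 7 buffer cleaves F1 to the dialdehyde F2, which is reduced at once with NaBH4 in MeOH at −40 °C to 12. Lactonization of 12 returns the route to 13.

Step 3. What may go wrong:
- The tertiary potassium alkoxide may fragment by retro-aldol cleavage of the C1–C5 bond, driven by release of cyclobutene strain with the ester as acceptor.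
- An acyloin-type ring expansion may occur.
- The dienolate may be oxidized at the remote carbon C4.
- Face selection may be incomplete.

Fallback, which removes the acceptor for the fragmentation: 6 is saponified with LiOH in THF/water at 0 °C to the keto acid F3 (its C1 configuration is of no consequence). The dianion of F3, made with two equivalents of KN(SiMe3)2, is hydroxylated with the same oxaziridine to the hydroxy keto acid F4, in which a carboxylate cannot stabilize the carbanion that cleavage would require. Esterification of F4 with Me3SiCHN2 in MeOH/toluene returns the route to 8.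

Step 4. What may go wrong:
- Hydride may be delivered from the wrong face if the C8 and C5 sides of the chelate differ too little.
- The new C2 hydroxyl may lactonize onto the cis C6 ester.
- Zinc may promote a ketol shift.

Fallback, which replaces substrate control by catalyst control: asymmetric transfer hydrogenation of the aryl ketone of 8 with RuCl[(R,R)-TsDPEN](p-cymene) in HCO2H/Et3N. The (R,R) ligand is chosen by analogy with simple aryl alkyl ketones so as to give the (S)-carbinol. It runs directly from 8 to 9 and makes no new compound (none, F0); 9 is again ketalized without purification.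

Step 9. What may go wrong:
- Hydride may be delivered anti to the C4 arm if plain steric approach control overrides the alkoxy-directed inside attack, giving the C6 epimer.
- The acetonide may be lost, or C2 ionized, by the Lewis acid.

Fallback, which inverts the order in which hydrogen and arene reach C6, so that the same steric preference gives the wanted epimer: 14 is reduced with i-Bu2AlH in CH2Cl2 at −78 °C to the lactol F5, which is acetylated (Ac2O, pyridine) to the acetate F6. Ionization of F6 with SnCl4 in CH2Cl2 at low temperature in the presence of 1,2-dimethoxybenzene lets the arene attack the C6 oxocarbenium ion para to a methoxy group and anti to C4. This returns the route to 17.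

Step 13. What may go wrong:
- The tertiary C1 alkoxide may close to an oxetane.
- Grob-type fragmentation across C1–C5 may compete.
- Closure may be slow because the product is trans-fused.

Fallback, which keeps the tertiary oxygen covalently bound while the secondary one reacts: 20 is heated with Bu2SnO in toluene with removal of water to give the dibutylstannylene acetal F7. Heating F7 in DMF with Bu4NBr (cat.) alkylates the less hindered C2 oxygen with the C4 tosylate, and aqueous work-up releases 21.

## Further compounds

F1 | step 6 | methyl 8-(3,4-dimethoxyphenyl)-1,2-dihydroxy-6,6-dimethyl-5,7-dioxaspiro[3.4]octane-3-carboxylate (cis-diol anti to the ester; other centres as in 10) | COC(=O)[C@@H]1[C@@H](O)[C@@H](O)[C@@]12OC(C)(C)O[C@H]2c3ccc(OC)c(OC)c3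
F2 | step 6 | methyl 2-[5-(3,4-dimethoxyphenyl)-4-formyl-2,2-dimethyl-1,3-dioxolan-4-yl]-3-oxopropanoate (dialdehyde, spatial arrangement as in 12) | COC(=O)[C@H](C=O)[C@@]1(C=O)OC(C)(C)O[C@H]1c2ccc(OC)c(OC)c2
F3 | step 3 | (1R,2S)-2-(3,4-dimethoxybenzoyl)cyclobut-3-ene-1-carboxylic acid | OC(=O)[C@@H]1C=C[C@@H]1C(=O)c2ccc(OC)c(OC)c2
F4 | step 3 | (1R,2R)-2-(3,4-dimethoxybenzoyl)-2-hydroxycyclobut-3-ene-1-carboxylic acid | OC(=O)[C@@H]1C=C[C@]1(O)C(=O)c2ccc(OC)c(OC)c2
F0 | step 4 | none | none
F5 | step 9 | (4S,5S,9R)-9-({[tert-butyl(diphenyl)silyl]oxy}methyl)-4-(3,4-dimethoxyphenyl)-2,2-dimethyl-1,3,7-trioxaspiro[4.4]nonan-8-ol (both anomers) | OC1OC[C@@]2(OC(C)(C)O[C@H]2c3ccc(OC)c(OC)c3)[C@H]1CO[Si](c4ccccc4)(c5ccccc5)C(C)(C)C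
F6 | step 9 | (4S,5S,9R)-9-({[tert-butyl(diphenyl)silyl]oxy}methyl)-4-(3,4-dimethoxyphenyl)-2,2-dimethyl-1,3,7-trioxaspiro[4.4]nonan-8-yl acetate (both anomers) | CC(=O)OC1OC[C@@]2(OC(C)(C)O[C@H]2c3ccc(OC)c(OC)c3)[C@H]1CO[Si](c4ccccc4)(c5ccccc5)C(C)(C)C
F7 | step 13 | dibutylstannylene acetal of 20 (2,2-dibutyl-1,3,2-dioxastannolane spanning O1 and O2, other centres as in 20) | COc1ccc([C@@H]2OC[C@@]3(O[Sn](CCCC)(CCCC)O[C@H]3c4ccc(OC)c(OC)c4)[C@H]2COS(=O)(=O)c5ccc(C)cc5)cc1OC
A1 | alternative 1 | lactone diol with the C6 tert-butyldimethylsilyl ether (C8 as lactone carbonyl, C4 as O-methylene) | O=C1OC[C@@H]([C@@H](O[Si](C)(C)C(C)(C)C)c2ccc(OC)c(OC)c2)[C@@]1(O)[C@@H](O)c3ccc(OC)c(OC)c3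
A2 | alternative 1 | (E)-benzylidene lactone, substrate of the dihydroxylation | O=C1OC[C@@H]([C@@H](O[Si](C)(C)C(C)(C)C)c2ccc(OC)c(OC)c2)/C1=C\c3ccc(OC)c(OC)c3
A3 | alternative 2 | triethylsilyl ether of 21 | COc1ccc(cc1OC)[C@@H]2OC[C@]3(O[Si](CC)(CC)CC)[C@H](c4ccc(OC)c(OC)c4)OC[C@@H]23
A4 | alternative 2 | open-chain C4,C8 bis-tosylate with free C2 and C6 hydroxyls and the C1 triethylsilyl ether | COc1ccc(cc1OC)[C@H](O)[C@H](COS(=O)(=O)c2ccc(C)cc2)[C@](O[Si](CC)(CC)CC)(COS(=O)(=O)c3ccc(C)cc3)[C@@H](O)c4ccc(OC)c(OC)c4
A5 | alternative 3 | 2-aryl-3-vinyl oxolane (ring A) with the C2 triisopropylsilyl ether | COc1ccc(cc1OC)[C@@H]1OC[C@](O)([C@@H](O[Si](C(C)C)(C(C)C)C(C)C)c2ccc(OC)c(OC)c2)[C@H]1C=C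
A6 | alternative 3 | (E)-allylsilane C1,C8 diol with the C2 triisopropylsilyl ether | C[Si](C)(C)C/C=C/[C@](O)(CO)[C@@H](O[Si](C(C)C)(C(C)C)C(C)C)c1ccc(OC)c(OC)c1
A7 | alternative 3 | 3,4-dimethoxybenzaldehyde dimethyl acetal | COC(OC)c1ccc(OC)c(OC)c1
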